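The route disconnects the O1–C7a bond of the dihydrobenzofuran. In ring A (C3a, C4–C7, C7a) the ring oxygen O1 is attached at C7a, next to the side-chain carbon C3a and in a 1,3-relation to the oxygenated C6, which lies para to C3a. That pattern results when a para-alkylphenol is oxidised to a cyclohexadienone and a side-chain hydroxyl adds to the neighbouring enone carbon. One operation thus oxidises the phenol, closes the furan ring by oxa-Michael addition and restores aromatic ring A. The precursor is the open-chain (1R,2R)-2-(4-hydroxyphenyl)-1-(3,4,5-trimethoxyphenyl)propan-1-ol, its two stereocentres set by an Evans syn-aldol.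

Key step: step 7

Remark: the target is read as the (2R,3R) isomer, with the C2 aryl and C3 methyl groups trans. Several intermediates change CIP descriptor at the methyl-bearing carbon through priority changes only, without any inversion.

Step 1
Reactants: 1 4-(benzyloxy)phenylacetic acid; 2 (R)-4-benzyl-1,3-oxazolidin-2-one
Product: 4 (4R)-4-benzyl-3-{2-[4-(benzyloxy)phenyl]acetyl}-1,3-oxazolidin-2-one, via mixed pivalic anhydride 3 (not isolated)
Conditions: PivCl, Et3N, THF, −20 °C; then 2, LiCl, −20 °C → rt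
Reagents that add atoms: none
Why: N-acylation of the oxazolidinone through the mixed anhydride (LiCl/Et3N activation of the N–H) should occur at the unhindered arylacetyl carbonyl and not at the pivaloyl carbonyl; no stereocentre is formed.

Step 2
Reactants: 4 (4R)-4-benzyl-3-{2-[4-(benzyloxy)phenyl]acetyl}-1,3-oxazolidin-2-one; 5 3,4,5-trimethoxybenzaldehyde
Product: 8 (4R)-4-benzyl-3-[(2R,3R)-2-[4-(benzyloxy)phenyl]-3-hydroxy-3-(3,4,5-trimethoxyphenyl)propanoyl]-1,3-oxazolidin-2-one, via boron enolate 6 (not isolated), via boron aldolate 7 (not isolated)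
Conditions: Bu2BOTf, i-Pr2NEt, CH2Cl2, −78 → 0 °C; 5, −78 → 0 °C; then pH 7 buffer, MeOH, H2O2, 0 °C
Reagents that add atoms: none
Why: Evans syn-aldol reaction, in which the Z-dibutylboron enolate reacts through a Zimmerman–Traxler chair and the aldehyde approaches the enolate face remote from the benzyl group of the (R)-auxiliary, which should set both new centres (2R,3R, syn).

Step 3
Reactants: 8 (4R)-4-benzyl-3-[(2R,3R)-2-[4-(benzyloxy)phenyl]-3-hydroxy-3-(3,4,5-trimethoxyphenyl)propanoyl]-1,3-oxazolidin-2-one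
Product: 9 (1R,2S)-2-[4-(benzyloxy)phenyl]-1-(3,4,5-trimethoxyphenyl)propane-1,3-diol
Conditions: LiBH4, MeOH (1 equiv), THF, 0 °C
Reagents that add atoms: none
Why: Reductive cleavage of the N-acyloxazolidinone by LiBH4 (hydride attack at the exocyclic imide carbonyl) should give the primary alcohol and free auxiliary 2 without touching either stereocentre, the change from 2R to 2S being a CIP priority effect only.

Step 4
Reactants: 9 (1R,2S)-2-[4-(benzyloxy)phenyl]-1-(3,4,5-trimethoxyphenyl)propane-1,3-diol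
Product: 10 (2S,3R)-2-[4-(benzyloxy)phenyl]-3-hydroxy-3-(3,4,5-trimethoxyphenyl)propyl 4-methylbenzenesulfonate
Conditions: TsCl (1.05 equiv), Et3N, DMAP (cat.), CH2Cl2, 0 °C
Reagents that add atoms: p-toluenesulfonyl chloride, Cc1ccc(cc1)S(=O)(=O)Cl
Why: Selective sulfonylation of a 1,3-diol, in which the unhindered primary hydroxyl should react well ahead of the hindered secondary benzylic hydroxyl.

Step 5
Reactants: 10 (2S,3R)-2-[4-(benzyloxy)phenyl]-3-hydroxy-3-(3,4,5-trimethoxyphenyl)propyl 4-methylbenzenesulfonate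
Product: 11 (1R,2R)-2-[4-(benzyloxy)phenyl]-1-(3,4,5-trimethoxyphenyl)propan-1-ol
Conditions: LiAlH4, THF, 0 °C → rt
Reagents that add atoms: none
Why: SN2 hydride displacement of the primary tosylate (the alkoxyaluminate formed at the secondary hydroxyl can deliver hydride internally) should turn CH2OTs into the C3 methyl group without affecting either stereocentre, the descriptor change 2S to 2R being a CIP priority effect only.

Step 6
Reactants: 11 (1R,2R)-2-[4-(benzyloxy)phenyl]-1-(3,4,5-trimethoxyphenyl)propan-1-ol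
Product: 12 4-[(1R,2R)-1-hydroxy-1-(3,4,5-trimethoxyphenyl)propan-2-yl]phenol
Conditions: H2 (1 atm), Pd/C, EtOAc, rt
Reagents that add atoms: none
Why: Catalytic hydrogenolysis of the aryl benzyl ether over Pd/C in a neutral solvent is much faster than C–O cleavage of the secondary benzylic alcohol, so only the phenol should be unveiled.

Step 7
Reactants: 12 4-[(1R,2R)-1-hydroxy-1-(3,4,5-trimethoxyphenyl)propan-2-yl]phenol
Product: 15 (2R,3R)-3-methyl-2-(3,4,5-trimethoxyphenyl)-2,3-dihydro-1-benzofuran-6-ol, via methoxydienone 13 (not isolated), via bicyclic enone 14 (not isolated)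
Conditions: PhI(OAc)2 (1.05 equiv), MeOH, 0 °C; concentrate; then TsOH·H2O (10 mol%), CH2Cl2, 0 °C → rt
Reagents that add atoms: none
Why: The trivalent iodine reagent oxidises the phenol by two electrons to a phenoxenium equivalent that methanol traps at the para carbon C3a, giving the 4-methoxycyclohexa-2,5-dienone 13; under acid catalysis the C2 hydroxyl adds to the adjacent enone carbon C7a (oxa-Michael) to give cis-fused 14, and loss of methanol from C3a followed by loss of the C7a proton restores ring A with O1 now on C7a. The closest known reaction type is the oxidation of 4-(2-hydroxyethyl)phenols to quinols or quinol ethers, their intramolecular oxa-Michael closure to tetrahydrobenzofuran-6-ones and acid-mediated aromatisation to 2,3-dihydrobenzofuran-6-ols. The single ring formed, the dihydrofuran, closes in the 5-exo-trig mode (O1 onto C7a with the C7a=C7 bond outside the new ring), a four-membered spiro ether through attack at C3a being far less favourable. No stereocentre of 15 is created here: C2 and C3 are carried over from 12 because no bond to either is broken, the two enone β-carbons of the symmetric dienone lead to the same arene, and the transient centres C3a and C7a of 14 disappear on aromatisation. The selectivity needed is oxidation of the phenol beside the trimethoxyphenyl ring, secured because aryl methyl ethers are inert to PhI(OAc)2 in methanol, and aromatisation without ionising the benzylic C2–O bond, secured by using only catalytic sulfonic acid at room temperature on a ring whose trans arrangement is in any case the more stable one. The acid is added only after the oxidant has been consumed, so that the electron-rich phenol 15 is not exposed to it.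

Step 8
Reactants: 15 (2R,3R)-3-methyl-2-(3,4,5-trimethoxyphenyl)-2,3-dihydro-1-benzofuran-6-ol
Product: 16 (2R,3R)-5-bromo-3-methyl-2-(3,4,5-trimethoxyphenyl)-2,3-dihydro-1-benzofuran-6-ol
Conditions: NBS (1.0 equiv), CH2Cl2, −40 → 0 °C
Reagents that add atoms: N-bromosuccinimide, O=C1CCC(=O)N1Br
Why: Electrophilic aromatic bromination of a phenol, expected at C5 because this carbon is ortho to the C6 hydroxyl and para to O1 and is less hindered than C7 between the two oxygens, while the free phenol ring is far more reactive than the trimethoxyphenyl ring.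

Step 9
Reactants: 16 (2R,3R)-5-bromo-3-methyl-2-(3,4,5-trimethoxyphenyl)-2,3-dihydro-1-benzofuran-6-ol
Product: 17 (2R,3R)-5-bromo-6-methoxy-3-methyl-2-(3,4,5-trimethoxyphenyl)-2,3-dihydro-1-benzofuran
Conditions: MeI, K2CO3, acetone, 50 °C
Reagents that add atoms: iodomethane, CI
Why: Williamson O-methylation of the phenoxide, the only acidic site in the molecule, should install the C6 methoxy group without affecting the stereocentres.

Step 10
Reactants: 17 (2R,3R)-5-bromo-6-methoxy-3-methyl-2-(3,4,5-trimethoxyphenyl)-2,3-dihydro-1-benzofuran; 18 4,4,5,5-tetramethyl-2-[(1E)-prop-1-en-1-yl]-1,3,2-dioxaborolane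
Product: 19 (2R,3R)-6-methoxy-3-methyl-5-[(1E)-prop-1-en-1-yl]-2-(3,4,5-trimethoxyphenyl)-2,3-dihydro-1-benzofuran (target)
Conditions: Pd(OAc)2 (cat.), SPhos, K3PO4, toluene–H2O, 90 °C
Reagents that add atoms: none
Why: Suzuki–Miyaura cross-coupling, in which oxidative addition of the aryl bromide to zerovalent palladium, transmetalation of the alkenyl boronate and reductive elimination proceed with retention of alkene geometry, so the E configuration of 18 should be transferred intact while C2 and C3 are not involved.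

Compound list
1 | 4-(benzyloxy)phenylacetic acid | OC(=O)Cc1ccc(OCc2ccccc2)cc1 | starting material
2 | (R)-4-benzyl-1,3-oxazolidin-2-one | O=C1OC[C@@H](Cc2ccccc2)N1 | starting material
3 | 2-[4-(benzyloxy)phenyl]acetic 2,2-dimethylpropanoic anhydride (mixed pivalic anhydride) | CC(C)(C)C(=O)OC(=O)Cc1ccc(OCc2ccccc2)cc1 | intermediate
4 | (4R)-4-benzyl-3-{2-[4-(benzyloxy)phenyl]acetyl}-1,3-oxazolidin-2-one | O=C1OC[C@@H](Cc2ccccc2)N1C(=O)Cc1ccc(OCc2ccccc2)cc1 | intermediate
5 | 3,4,5-trimethoxybenzaldehyde | COc1cc(C=O)cc(OC)c1OC | starting material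
6 | (Z)-dibutylboron enolate of 4 (O-boron and aryl group cis) | CCCCB(CCCC)O/C(N1[C@H](Cc2ccccc2)COC1=O)=C\c1ccc(OCc2ccccc2)cc1 | intermediate
7 | O-dibutylboryl aldolate of 8 | CCCCB(CCCC)O[C@@H](c1cc(OC)c(OC)c(OC)c1)[C@@H](c1ccc(OCc2ccccc2)cc1)C(=O)N1[C@H](Cc2ccccc2)COC1=O | intermediate
8 | (4R)-4-benzyl-3-[(2R,3R)-2-[4-(benzyloxy)phenyl]-3-hydroxy-3-(3,4,5-trimethoxyphenyl)propanoyl]-1,3-oxazolidin-2-one | O=C1OC[C@@H](Cc2ccccc2)N1C(=O)[C@H](c1ccc(OCc2ccccc2)cc1)[C@@H](O)c1cc(OC)c(OC)c(OC)c1 | intermediate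
9 | (1R,2S)-2-[4-(benzyloxy)phenyl]-1-(3,4,5-trimethoxyphenyl)propane-1,3-diol | OC[C@H](c1ccc(OCc2ccccc2)cc1)[C@@H](O)c1cc(OC)c(OC)c(OC)c1 | intermediate
10 | (2S,3R)-2-[4-(benzyloxy)phenyl]-3-hydroxy-3-(3,4,5-trimethoxyphenyl)propyl 4-methylbenzenesulfonate | Cc1ccc(cc1)S(=O)(=O)OC[C@H](c1ccc(OCc2ccccc2)cc1)[C@@H](O)c1cc(OC)c(OC)c(OC)c1 | intermediate
11 | (1R,2R)-2-[4-(benzyloxy)phenyl]-1-(3,4,5-trimethoxyphenyl)propan-1-ol | C[C@H](c1ccc(OCc2ccccc2)cc1)[C@@H](O)c1cc(OC)c(OC)c(OC)c1 | intermediate
12 | 4-[(1R,2R)-1-hydroxy-1-(3,4,5-trimethoxyphenyl)propan-2-yl]phenol | O[C@@H](c1cc(OC)c(OC)c(OC)c1)[C@@H](c1ccc(O)cc1)C | intermediate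
13 | 4-[(1R,2S)-1-hydroxy-1-(3,4,5-trimethoxyphenyl)propan-2-yl]-4-methoxycyclohexa-2,5-dien-1-one | O[C@@H](c1cc(OC)c(OC)c(OC)c1)[C@@H](C1(OC)C=CC(=O)C=C1)C | intermediate
14 | (2R,3S)-3a-methoxy-3-methyl-2-(3,4,5-trimethoxyphenyl)-3,3a,7,7a-tetrahydro-1-benzofuran-6(2H)-one, cis-fused; both cis-fused C3a/C7a diastereomers are expected and converge on 15, so these two centres are left open | O=C1C=CC2(OC)[C@@H](C)[C@H](c3cc(OC)c(OC)c(OC)c3)OC2C1 | intermediate
15 | (2R,3R)-3-methyl-2-(3,4,5-trimethoxyphenyl)-2,3-dihydro-1-benzofuran-6-ol | Oc1ccc2c(c1)O[C@@H](c1cc(OC)c(OC)c(OC)c1)[C@@H]2C | intermediate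
16 | (2R,3R)-5-bromo-3-methyl-2-(3,4,5-trimethoxyphenyl)-2,3-dihydro-1-benzofuran-6-ol | Brc1cc2c(cc1O)O[C@@H](c1cc(OC)c(OC)c(OC)c1)[C@@H]2C | intermediate
17 | (2R,3R)-5-bromo-6-methoxy-3-methyl-2-(3,4,5-trimethoxyphenyl)-2,3-dihydro-1-benzofuran | Brc1cc2c(cc1OC)O[C@@H](c1cc(OC)c(OC)c(OC)c1)[C@@H]2C | intermediate
18 | 4,4,5,5-tetramethyl-2-[(1E)-prop-1-en-1-yl]-1,3,2-dioxaborolane | C/C=C/B1OC(C)(C)C(C)(C)O1 | starting material
19 | (2R,3R)-6-methoxy-3-methyl-5-[(1E)-prop-1-en-1-yl]-2-(3,4,5-trimethoxyphenyl)-2,3-dihydro-1-benzofuran | C/C=C/c1cc2c(cc1OC)O[C@@H](c1cc(OC)c(OC)c(OC)c1)[C@@H]2C | target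

Total step count: 10. Longest linear sequence: 10 steps (1 to 19).

Steps most likely to fail

Step 7. At the phenoxenium stage the C2–C3 bond may fragment (retro-Prins-type release of the aryl aldehyde), or the C3 proton may be lost to a quinone methide, which would also erase C3. The oxa-Michael addition of the hindered secondary alcohol may lag behind these pathways, and the product phenol may be over-oxidised. The fallback makes the same O1–C7a bond by a known copper-catalysed intramolecular Ullmann etherification of an aryl bromide and sets out from 2 and 5. Purchased (2-bromo-4-methoxyphenyl)acetic acid F1 is joined to 2 as in step 1 to give (4R)-4-benzyl-3-[2-(2-bromo-4-methoxyphenyl)acetyl]-1,3-oxazolidin-2-one F2. The Bu2BOTf syn-aldol with 5 should give (4R)-4-benzyl-3-[(2R,3R)-2-(2-bromo-4-methoxyphenyl)-3-hydroxy-3-(3,4,5-trimethoxyphenyl)propanoyl]-1,3-oxazolidin-2-one F3. LiBH4 then gives (1R,2S)-2-(2-bromo-4-methoxyphenyl)-1-(3,4,5-trimethoxyphenyl)propane-1,3-diol F4, and TsCl/Et3N gives (2S,3R)-2-(2-bromo-4-methoxyphenyl)-3-hydroxy-3-(3,4,5-trimethoxyphenyl)propyl 4-methylbenzenesulfonate F5. LiEt3BH (THF, 0 °C, chosen to spare the aryl bromide) gives (1R,2R)-2-(2-bromo-4-methoxyphenyl)-1-(3,4,5-trimethoxyphenyl)propan-1-ol F6. CuI, 1,10-phenanthroline and Cs2CO3 in toluene at 110 °C should close the ring to (2R,3R)-6-methoxy-3-methyl-2-(3,4,5-trimethoxyphenyl)-2,3-dihydro-1-benzofuran F7. NBS (MeCN, 0 °C) is expected to brominate C5, para to O1 on the resorcinol-diether ring, and the fallback comes back to the route at 17.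

Step 8. Bromination may occur at C7, occur twice, or spill onto the trimethoxyphenyl ring. The fallback sets out from 15 and replaces halogenation and cross-coupling by formylation and olefination. Magnesium-phenoxide-directed ortho-formylation (MgCl2, Et3N, paraformaldehyde, MeCN, reflux) can only occur ortho to the hydroxyl on ring A and stops after one formyl group. It should give (2R,3R)-6-hydroxy-3-methyl-2-(3,4,5-trimethoxyphenyl)-2,3-dihydro-1-benzofuran-5-carbaldehyde F8. MeI/K2CO3 gives (2R,3R)-6-methoxy-3-methyl-2-(3,4,5-trimethoxyphenyl)-2,3-dihydro-1-benzofuran-5-carbaldehyde F9. Julia–Kocienski olefination with purchased 5-(ethylsulfonyl)-1-phenyl-1H-tetrazole and KHMDS (DME, −60 °C → rt) then builds the E-propenyl group, and the fallback comes back to the route at 19. Any Z isomer would be isomerised with catalytic PdCl2(MeCN)2.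

Step 5. The neighbouring alkoxide may displace the tosylate (oxetane formation), or the electron-rich aryl group may participate, in place of clean hydride delivery. The fallback sets out from 9 and removes the oxygen by a radical chain under neutral conditions. PPh3, I2 and imidazole (CH2Cl2, 0 °C) should convert the primary hydroxyl selectively into (1R,2R)-2-[4-(benzyloxy)phenyl]-3-iodo-1-(3,4,5-trimethoxyphenyl)propan-1-ol F10. Bu3SnH with AIBN (toluene, 80 °C) reduces the C–I bond, and the fallback comes back to the route at 11.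

Further compounds
F1 | step 7 | (2-bromo-4-methoxyphenyl)acetic acid | OC(=O)Cc1ccc(OC)cc1Br
F2 | step 7 | (4R)-4-benzyl-3-[2-(2-bromo-4-methoxyphenyl)acetyl]-1,3-oxazolidin-2-one | O=C1OC[C@@H](Cc2ccccc2)N1C(=O)Cc1ccc(OC)cc1Br
F3 | step 7 | (4R)-4-benzyl-3-[(2R,3R)-2-(2-bromo-4-methoxyphenyl)-3-hydroxy-3-(3,4,5-trimethoxyphenyl)propanoyl]-1,3-oxazolidin-2-one | O=C1OC[C@@H](Cc2ccccc2)N1C(=O)[C@H](c1ccc(OC)cc1Br)[C@@H](O)c1cc(OC)c(OC)c(OC)c1
F4 | step 7 | (1R,2S)-2-(2-bromo-4-methoxyphenyl)-1-(3,4,5-trimethoxyphenyl)propane-1,3-diol | OC[C@H](c1ccc(OC)cc1Br)[C@@H](O)c1cc(OC)c(OC)c(OC)c1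
F5 | step 7 | (2S,3R)-2-(2-bromo-4-methoxyphenyl)-3-hydroxy-3-(3,4,5-trimethoxyphenyl)propyl 4-methylbenzenesulfonate | Cc1ccc(cc1)S(=O)(=O)OC[C@H](c1ccc(OC)cc1Br)[C@@H](O)c1cc(OC)c(OC)c(OC)c1
F6 | step 7 | (1R,2R)-2-(2-bromo-4-methoxyphenyl)-1-(3,4,5-trimethoxyphenyl)propan-1-ol | C[C@H](c1ccc(OC)cc1Br)[C@@H](O)c1cc(OC)c(OC)c(OC)c1
F7 | step 7 | (2R,3R)-6-methoxy-3-methyl-2-(3,4,5-trimethoxyphenyl)-2,3-dihydro-1-benzofuran | COc1ccc2c(c1)O[C@@H](c1cc(OC)c(OC)c(OC)c1)[C@@H]2C
F8 | step 8 | (2R,3R)-6-hydroxy-3-methyl-2-(3,4,5-trimethoxyphenyl)-2,3-dihydro-1-benzofuran-5-carbaldehyde | O=Cc1cc2c(cc1O)O[C@@H](c1cc(OC)c(OC)c(OC)c1)[C@@H]2C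
F9 | step 8 | (2R,3R)-6-methoxy-3-methyl-2-(3,4,5-trimethoxyphenyl)-2,3-dihydro-1-benzofuran-5-carbaldehyde | O=Cc1cc2c(cc1OC)O[C@@H](c1cc(OC)c(OC)c(OC)c1)[C@@H]2C
F10 | step 5 | (1R,2R)-2-[4-(benzyloxy)phenyl]-3-iodo-1-(3,4,5-trimethoxyphenyl)propan-1-ol | IC[C@H](c1ccc(OCc2ccccc2)cc1)[C@@H](O)c1cc(OC)c(OC)c(OC)c1
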